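**Plan**

1. Numbering: oxane ring O1, C2 (aryl), C3 (arm), C4 (OH), C5, C6 (arylethyl); the arm is a hept-1-en-3-yl group, C3' on C3 and C4' its carbinol carbon. Retrosynthetic cuts, in order: the five O–Si bonds; the styrene C1'=C2' (back to a vinyl group on C3'); C2–aryl and C2–H (back to a δ-lactone carbonyl); the ring bond C3–C4; C3'–vinyl and C3–Br (back to an (E)-enoate); the alkyne–C4' bond and the ester C–O bond; C5–C6.
2. Forward: 3-arylpropanal is allylated (C6), the alkene is cut to a masked C4 aldehyde, the C6 alcohol is acylated with propiolic acid, the ynoate is joined to 4-arylbutanal (C4'), reduced to the (E)-enoate, vinylated at C3' and brominated at C3. The only ring (the oxane) then closes at C3–C4 as a lactone; C2 is arylated and reduced, and the styrene is completed last.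
3. Enabling feature: with C2 at the carboxyl level the ring O1–C2–C3–C4–C5–C6 is a β-hydroxy-δ-lactone. C3 is then an ester α-carbon and C4 a β-carbinol that is 1,3 to C6. The axial C4–OH trans to the C6 arm is what a metal bridging the enolate oxygen on C2 and the aldehyde oxygen on C4 delivers.
4. Stereochemistry: C6 from catalytic asymmetric allylation; C4' from catalytic asymmetric alkynylation; C3' from anti-selective copper addition next to C4'; C3 and C4 from the chelated aldol closure under control of C6; C2 from axial hydride delivery to the cyclic oxocarbenium ion; the (E)-alkene from cross-metathesis.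

Key step: step 11

Assumption: (R)-BINOL/Ti(OiPr)4 and (R,R)-ProPhenol/Me2Zn are taken to deliver the allyl and alkynyl groups to the Re faces of the two aldehydes; if the opposite sense were found, the antipodal ligand would be used.

Abbreviations: TBS = tert-butyldimethylsilyl; Ar = 4-(TBSO)C6H4.

**Route**

Step 1
Reactants: 1 tert-butyl(4-iodophenoxy)dimethylsilane; 2 prop-2-en-1-ol
Product: 3 3-Ar-propanal
Conditions: Pd(OAc)2 (3 mol%), n-Bu4NCl, NaHCO3, DMF, 45 °C
Reagents that add atoms: none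
Why: Heck arylation of an allylic alcohol under ligand-free phase-transfer conditions, in which aryl–Pd adds to the terminal carbon and β-hydride elimination toward the carbinol releases the enol and hence the aldehyde; no stereocentre is formed.

Step 2
Reactants: 3 3-Ar-propanal; 4 allyltributylstannane
Product: 5 (3S)-1-Ar-hex-5-en-3-ol
Conditions: Ti(OiPr)4 (10 mol%), (R)-BINOL (20 mol%), 4 Å molecular sieves, CH2Cl2, −20 °C; then aq. NaHCO3
Reagents that add atoms: none
Why: Keck asymmetric allylation, in which the chiral Ti–BINOL Lewis acid activates the aldehyde and the stannane should add to its Re face, setting the future C6 as S.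

Step 3
Reactants: 5 (3S)-1-Ar-hex-5-en-3-ol
Product: 7 (3S)-1,1-dimethoxy-5-Ar-pentan-3-ol, via hydroxy aldehyde 6 (not isolated)
Conditions: O3, CH2Cl2/MeOH, −78 °C (Sudan Red 7B end point); Me2S, −78 → 20 °C; then HC(OMe)3, PPTS (cat.), 20 °C
Reagents that add atoms: ozone, [O-][O+]=O (carbonyl oxygen of intermediate 6 only); trimethyl orthoformate, COC(OC)OC (the two methoxy groups of 7)
Why: Ozonolysis of the terminal alkene with reductive work-up gives the β-hydroxy aldehyde, which is trapped at once as its dimethyl acetal by acid-catalysed acetalisation; the indicator end point should spare the silyloxy arene and C6 is untouched.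

Step 4
Reactants: 7 (3S)-1,1-dimethoxy-5-Ar-pentan-3-ol; 8 propiolic acid
Product: 9 (3S)-1,1-dimethoxy-5-Ar-pentan-3-yl prop-2-ynoate
Conditions: DCC, DMAP (5 mol%), CH2Cl2, −20 → 0 °C
Reagents that add atoms: none
Why: Steglich esterification run cold so that the propiolate does not polymerise; the C6–O bond is not broken, so configuration is retained.

Step 5
Reactants: 1 tert-butyl(4-iodophenoxy)dimethylsilane; 10 but-3-en-1-ol
Product: 11 4-Ar-butanal
Conditions: Pd(OAc)2 (3 mol%), n-Bu4NCl, NaHCO3, DMF, 50 °C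
Reagents that add atoms: none
Why: Heck arylation of a homoallylic alcohol with chain walking, in which palladium migrates by β-hydride elimination and re-addition to the carbinol carbon and leaves as the aldehyde; no stereocentre is formed.

Step 6
Reactants: 9 (3S)-1,1-dimethoxy-5-Ar-pentan-3-yl prop-2-ynoate; 11 4-Ar-butanal
Product: 12 (3S)-1,1-dimethoxy-5-Ar-pentan-3-yl (4S)-4-hydroxy-7-Ar-hept-2-ynoate
Conditions: (R,R)-ProPhenol (20 mol%), Ph3P=O (40 mol%), Me2Zn (2 equiv), toluene, 0 °C (9 limiting, 11 1.5 equiv); then H2O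
Reagents that add atoms: none
Why: Zinc–ProPhenol-catalysed asymmetric alkynylation of an aldehyde, in which the dinuclear zinc complex metalates the propiolate C–H and should deliver the alkynyl group to the Re face of 11, setting the future C4' as S.

Step 7
Reactants: 12 (3S)-1,1-dimethoxy-5-Ar-pentan-3-yl (4S)-4-hydroxy-7-Ar-hept-2-ynoate
Product: 13 (3S)-1,1-dimethoxy-5-Ar-pentan-3-yl (2E,4S)-4-hydroxy-7-Ar-hept-2-enoate
Conditions: NaAlH2(OCH2CH2OMe)2 (Red-Al, 1.6 equiv), THF, −78 °C; then aq. potassium sodium tartrate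
Reagents that add atoms: none
Why: Hydroxyl-directed trans-hydroalumination of a γ-hydroxy ynoate followed by protonolysis should give the (E)-enoate; the ester survives at −78 °C and C4' is untouched.

Step 8
Reactants: 13 (3S)-1,1-dimethoxy-5-Ar-pentan-3-yl (2E,4S)-4-hydroxy-7-Ar-hept-2-enoate
Product: 14 (3S)-1,1-dimethoxy-5-Ar-pentan-3-yl (2E,4S)-4-(TBSO)-7-Ar-hept-2-enoate
Conditions: TBSCl, imidazole, DMF, 20 °C
Reagents that add atoms: tert-butyldimethylsilyl chloride, CC(C)(C)[Si](C)(C)Cl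
Why: Standard silylation of the secondary alcohol; the γ-silyloxy group is also the control element for step 9.

Step 9
Reactants: 14 (3S)-1,1-dimethoxy-5-Ar-pentan-3-yl (2E,4S)-4-(TBSO)-7-Ar-hept-2-enoate; 15 vinylmagnesium bromide
Product: 17 (3S)-1,1-dimethoxy-5-Ar-pentan-3-yl (2RS,3S,4S)-2-bromo-3-ethenyl-4-(TBSO)-7-Ar-heptanoate, via silyl ketene acetal 16 (not isolated)
Conditions: 15 (3 equiv), CuI (0.2 equiv), Me3SiCl (4 equiv), THF, −78 °C; then NBS (3.5 equiv), THF, −78 °C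
Reagents that add atoms: N-bromosuccinimide, O=C1CCC(=O)N1Br; chlorotrimethylsilane, C[Si](C)(C)Cl (silyl group of intermediate 16 only)
Why: Copper-catalysed, Me3SiCl-accelerated conjugate addition of a vinyl Grignard reagent should occur anti to the γ-silyloxy group of the (E)-enoate (Felkin–Anh-type conformer with the C–O bond anti to the incoming copper), setting C3' in the 3,4-anti sense, and the silyl ketene acetal is then brominated by NBS to install the Reformatsky handle (the bromide-bearing carbon is formed as both epimers, which does not matter).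

Step 10
Reactants: 17 (3S)-1,1-dimethoxy-5-Ar-pentan-3-yl (2RS,3S,4S)-2-bromo-3-ethenyl-4-(TBSO)-7-Ar-heptanoate
Product: 18 (3S)-1-oxo-5-Ar-pentan-3-yl (2RS,3S,4S)-2-bromo-3-ethenyl-4-(TBSO)-7-Ar-heptanoate
Conditions: Amberlyst-15, acetone/H2O (20:1), 25 °C
Reagents that add atoms: water, O
Why: Acid-catalysed acetal hydrolysis under conditions that should leave aryl and secondary silyl ethers and the α-bromo ester intact; the β-acyloxy aldehyde is used at once to avoid β-elimination.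

Step 11
Reactants: 18 (3S)-1-oxo-5-Ar-pentan-3-yl (2RS,3S,4S)-2-bromo-3-ethenyl-4-(TBSO)-7-Ar-heptanoate
Product: 20 (3S,4S,6S)-4-hydroxy-6-(2-Ar-ethyl)-3-[(3R,4S)-4-(TBSO)-7-Ar-hept-1-en-3-yl]oxan-2-one, via samarium enolate 19 (not isolated)
Conditions: SmI2 (2.5 equiv, 0.1 M in THF), THF, −78 °C; then pH 7 aqueous buffer
Reagents that add atoms: samarium diiodide, I[Sm]I (samarium and iodide of intermediate 19 only)
Why: Two equivalents of SmI2 reduce the C–Br bond of 18, much faster than the aliphatic aldehyde, to the trivalent samarium ester enolate 19, which adds to the tethered aldehyde in an intramolecular Reformatsky-type aldol; the closest known reaction is the SmI2-promoted cyclisation of β-(α-bromoacyloxy) aldehydes to β-hydroxy-δ-lactones. The oxan-2-one ring closes by 6-(enolendo)-exo-trig attack of C3 on the C4 carbonyl. Samarium bridges the enolate oxygen on C2 and the aldehyde oxygen, so the transition state is a bicyclo[3.3.1]-type double chair in which the C4 oxygen is forced axial on the forming lactone ring; C4 is therefore set trans to the C6 arylethyl arm, which stays equatorial to avoid a 1,3-diaxial clash with the Sm–O bridge (1,3-induction from C6). C3 is set by the enolate geometry: the branched arm should prefer the position cis to O–Sm (Z enolate), which becomes equatorial and cis to the C4 hydroxyl, and because C3 is α to the lactone carbonyl a minor epimer could be equilibrated to this more stable arrangement. The step needs reduction of the bromide in preference to the aldehyde and no β-elimination from the enolate; the low temperature and absence of HMPA should secure the first, and the second is secured because the only oxygen leaving group of the acyl part (OTBS on C4') is γ, not β, to the enolate carbon.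

Step 12
Reactants: 20 (3S,4S,6S)-4-hydroxy-6-(2-Ar-ethyl)-3-[(3R,4S)-4-(TBSO)-7-Ar-hept-1-en-3-yl]oxan-2-one; 1 tert-butyl(4-iodophenoxy)dimethylsilane
Product: 21 (3S,4S,6S)-2-Ar-6-(2-Ar-ethyl)-3-[(3R,4S)-4-(TBSO)-7-Ar-hept-1-en-3-yl]oxane-2,4-diol (both C2 anomers, in equilibrium with the open hydroxy ketone)
Conditions: 1 (3 equiv), n-BuLi (3 equiv), THF, −78 °C; add 20, −78 °C; then AcOH, −78 °C
Reagents that add atoms: none
Why: Iodine–lithium exchange gives the aryllithium, which adds once to the lactone carbonyl because the tetrahedral adduct is stable at −78 °C; the first equivalent only removes the C4 hydroxyl proton, whose alkoxide cannot β-eliminate, and C2 is formed as a hemiketal of no stereochemical consequence.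

Step 13
Reactants: 21 (3S,4S,6S)-2-Ar-6-(2-Ar-ethyl)-3-[(3R,4S)-4-(TBSO)-7-Ar-hept-1-en-3-yl]oxane-2,4-diol
Product: 23 (2S,3S,4S,6S)-2-Ar-6-(2-Ar-ethyl)-3-[(3R,4S)-4-(TBSO)-7-Ar-hept-1-en-3-yl]oxan-4-ol, via oxocarbenium ion 22 (not isolated)
Conditions: Et3SiH (6 equiv), BF3·OEt2 (3 equiv), CH2Cl2/MeCN (1:1), −40 °C
Reagents that add atoms: none
Why: Ionic reduction of the hemiketal, in which BF3 ionises 21 to the aryl-stabilised cyclic oxocarbenium ion and Et3SiH should attack axially on the half-chair that keeps the C6 and C3 arms pseudoequatorial and the C4 oxygen pseudoaxial, placing the C2 aryl group equatorial (2,6-cis, 2,3-trans).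

Step 14
Reactants: 23 (2S,3S,4S,6S)-2-Ar-6-(2-Ar-ethyl)-3-[(3R,4S)-4-(TBSO)-7-Ar-hept-1-en-3-yl]oxan-4-ol; 24 tert-butyldimethyl(4-vinylphenoxy)silane
Product: 25 (2S,3S,4S,6S)-2-Ar-6-(2-Ar-ethyl)-3-[(1E,3R,4S)-4-(TBSO)-1,7-di-Ar-hept-1-en-3-yl]oxan-4-ol
Conditions: 24 (5 equiv), Hoveyda–Grubbs second-generation catalyst RuCl2(H2IMes)(=CH-C6H4-2-OiPr) (10 mol%), toluene, 70 °C
Reagents that add atoms: none
Why: Olefin cross-metathesis of the terminal vinyl group with an excess of the styrene partner should give the (E)-styrene under thermodynamic control, and the allylic stereocentre C3' is not touched.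

Step 15
Reactants: 25 (2S,3S,4S,6S)-2-Ar-6-(2-Ar-ethyl)-3-[(1E,3R,4S)-4-(TBSO)-1,7-di-Ar-hept-1-en-3-yl]oxan-4-ol
Product: 26 (2S,3S,4S,6S)-2-(4-hydroxyphenyl)-6-[2-(4-hydroxyphenyl)ethyl]-3-[(1E,3R,4S)-4-hydroxy-1,7-bis(4-hydroxyphenyl)hept-1-en-3-yl]oxan-4-ol (CNP0132332.1)
Conditions: n-Bu4NF (8 equiv), AcOH (8 equiv), THF, 0 → 25 °C
Reagents that add atoms: none
Why: Fluoride cleavage of the four aryl silyl ethers and the secondary silyl ether, buffered with acetic acid so that phenoxides cannot open the benzylic C2–O1 bond through a quinone methide.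

**Compound list**

1 | tert-butyl(4-iodophenoxy)dimethylsilane | CC(C)(C)[Si](C)(C)Oc1ccc(I)cc1 | starting material
2 | prop-2-en-1-ol (allyl alcohol) | C=CCO | starting material
3 | 3-[4-(TBSO)phenyl]propanal | O=CCCc1ccc(O[Si](C)(C)C(C)(C)C)cc1 | intermediate
4 | allyltributylstannane | C=CC[Sn](CCCC)(CCCC)CCCC | starting material
5 | (3S)-1-[4-(TBSO)phenyl]hex-5-en-3-ol | C=CC[C@@H](O)CCc1ccc(O[Si](C)(C)C(C)(C)C)cc1 | intermediate
6 | (3S)-3-hydroxy-5-[4-(TBSO)phenyl]pentanal (not isolated) | O=CC[C@@H](O)CCc1ccc(O[Si](C)(C)C(C)(C)C)cc1 | intermediate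
7 | (3S)-1,1-dimethoxy-5-[4-(TBSO)phenyl]pentan-3-ol | COC(OC)C[C@@H](O)CCc1ccc(O[Si](C)(C)C(C)(C)C)cc1 | intermediate
8 | propiolic acid | C#CC(=O)O | starting material
9 | (3S)-1,1-dimethoxy-5-[4-(TBSO)phenyl]pentan-3-yl prop-2-ynoate | COC(OC)C[C@H](CCc1ccc(O[Si](C)(C)C(C)(C)C)cc1)OC(=O)C#C | intermediate
10 | but-3-en-1-ol | C=CCCO | starting material
11 | 4-[4-(TBSO)phenyl]butanal | O=CCCCc1ccc(O[Si](C)(C)C(C)(C)C)cc1 | intermediate
12 | (3S)-1,1-dimethoxy-5-[4-(TBSO)phenyl]pentan-3-yl (4S)-4-hydroxy-7-[4-(TBSO)phenyl]hept-2-ynoate | COC(OC)C[C@H](CCc1ccc(O[Si](C)(C)C(C)(C)C)cc1)OC(=O)C#C[C@@H](O)CCCc1ccc(O[Si](C)(C)C(C)(C)C)cc1 | intermediate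
13 | (3S)-1,1-dimethoxy-5-[4-(TBSO)phenyl]pentan-3-yl (2E,4S)-4-hydroxy-7-[4-(TBSO)phenyl]hept-2-enoate | COC(OC)C[C@H](CCc1ccc(O[Si](C)(C)C(C)(C)C)cc1)OC(=O)/C=C/[C@@H](O)CCCc1ccc(O[Si](C)(C)C(C)(C)C)cc1 | intermediate
14 | (3S)-1,1-dimethoxy-5-[4-(TBSO)phenyl]pentan-3-yl (2E,4S)-4-(TBSO)-7-[4-(TBSO)phenyl]hept-2-enoate | COC(OC)C[C@H](CCc1ccc(O[Si](C)(C)C(C)(C)C)cc1)OC(=O)/C=C/[C@@H](O[Si](C)(C)C(C)(C)C)CCCc1ccc(O[Si](C)(C)C(C)(C)C)cc1 | intermediate
15 | vinylmagnesium bromide | C=C[Mg]Br | starting material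
16 | trimethylsilyl ketene acetal of the vinyl adduct of 14: ester enol C=C bearing OSiMe3 and the (3S)-acetal alkoxy group, chain carbons (3R,4S) by CIP, same spatial arrangement as in 17 (not isolated) | COC(OC)C[C@H](CCc1ccc(O[Si](C)(C)C(C)(C)C)cc1)OC(O[Si](C)(C)C)=C[C@@H](C=C)[C@@H](O[Si](C)(C)C(C)(C)C)CCCc1ccc(O[Si](C)(C)C(C)(C)C)cc1 | intermediate
17 | (3S)-1,1-dimethoxy-5-[4-(TBSO)phenyl]pentan-3-yl (2RS,3S,4S)-2-bromo-3-ethenyl-4-(TBSO)-7-[4-(TBSO)phenyl]heptanoate | COC(OC)C[C@H](CCc1ccc(O[Si](C)(C)C(C)(C)C)cc1)OC(=O)C(Br)[C@@H](C=C)[C@@H](O[Si](C)(C)C(C)(C)C)CCCc1ccc(O[Si](C)(C)C(C)(C)C)cc1 | intermediate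
18 | (3S)-1-oxo-5-[4-(TBSO)phenyl]pentan-3-yl (2RS,3S,4S)-2-bromo-3-ethenyl-4-(TBSO)-7-[4-(TBSO)phenyl]heptanoate | O=CC[C@H](CCc1ccc(O[Si](C)(C)C(C)(C)C)cc1)OC(=O)C(Br)[C@@H](C=C)[C@@H](O[Si](C)(C)C(C)(C)C)CCCc1ccc(O[Si](C)(C)C(C)(C)C)cc1 | intermediate
19 | (Z)-diiodosamarium ester enolate of debrominated 18 (trivalent samarium on the enolate oxygen, arm cis to O–Sm; not isolated) | O=CC[C@H](CCc1ccc(O[Si](C)(C)C(C)(C)C)cc1)O/C(O[Sm](I)I)=C/[C@@H](C=C)[C@@H](O[Si](C)(C)C(C)(C)C)CCCc1ccc(O[Si](C)(C)C(C)(C)C)cc1 | intermediate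
20 | (3S,4S,6S)-4-hydroxy-6-{2-[4-(TBSO)phenyl]ethyl}-3-{(3R,4S)-4-(TBSO)-7-[4-(TBSO)phenyl]hept-1-en-3-yl}oxan-2-one | C=C[C@H]([C@@H]1C(=O)O[C@@H](CCc2ccc(O[Si](C)(C)C(C)(C)C)cc2)C[C@@H]1O)[C@@H](O[Si](C)(C)C(C)(C)C)CCCc1ccc(O[Si](C)(C)C(C)(C)C)cc1 | intermediate
21 | (3S,4S,6S)-2-[4-(TBSO)phenyl]-6-{2-[4-(TBSO)phenyl]ethyl}-3-{(3R,4S)-4-(TBSO)-7-[4-(TBSO)phenyl]hept-1-en-3-yl}oxane-2,4-diol (C2 anomers) | C=C[C@H]([C@@H]1C(O)(c2ccc(O[Si](C)(C)C(C)(C)C)cc2)O[C@@H](CCc2ccc(O[Si](C)(C)C(C)(C)C)cc2)C[C@@H]1O)[C@@H](O[Si](C)(C)C(C)(C)C)CCCc1ccc(O[Si](C)(C)C(C)(C)C)cc1 | intermediate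
22 | cyclic 2-aryl oxocarbenium ion from 21 (C2=O1+, other centres as in 21; not isolated) | C=C[C@H]([C@@H]1C(c2ccc(O[Si](C)(C)C(C)(C)C)cc2)=[O+][C@@H](CCc2ccc(O[Si](C)(C)C(C)(C)C)cc2)C[C@@H]1O)[C@@H](O[Si](C)(C)C(C)(C)C)CCCc1ccc(O[Si](C)(C)C(C)(C)C)cc1 | intermediate
23 | (2S,3S,4S,6S)-2-[4-(TBSO)phenyl]-6-{2-[4-(TBSO)phenyl]ethyl}-3-{(3R,4S)-4-(TBSO)-7-[4-(TBSO)phenyl]hept-1-en-3-yl}oxan-4-ol | C=C[C@H]([C@@H]1[C@@H](c2ccc(O[Si](C)(C)C(C)(C)C)cc2)O[C@@H](CCc2ccc(O[Si](C)(C)C(C)(C)C)cc2)C[C@@H]1O)[C@@H](O[Si](C)(C)C(C)(C)C)CCCc1ccc(O[Si](C)(C)C(C)(C)C)cc1 | intermediate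
24 | tert-butyldimethyl(4-vinylphenoxy)silane | C=Cc1ccc(O[Si](C)(C)C(C)(C)C)cc1 | starting material
25 | (2S,3S,4S,6S)-2-[4-(TBSO)phenyl]-6-{2-[4-(TBSO)phenyl]ethyl}-3-{(1E,3R,4S)-4-(TBSO)-1,7-bis[4-(TBSO)phenyl]hept-1-en-3-yl}oxan-4-ol | CC(C)(C)[Si](C)(C)Oc1ccc(/C=C/[C@H]([C@@H]2[C@@H](c3ccc(O[Si](C)(C)C(C)(C)C)cc3)O[C@@H](CCc3ccc(O[Si](C)(C)C(C)(C)C)cc3)C[C@@H]2O)[C@@H](O[Si](C)(C)C(C)(C)C)CCCc2ccc(O[Si](C)(C)C(C)(C)C)cc2)cc1 | intermediate
26 | (2S,3S,4S,6S)-2-(4-hydroxyphenyl)-6-[2-(4-hydroxyphenyl)ethyl]-3-[(1E,3R,4S)-4-hydroxy-1,7-bis(4-hydroxyphenyl)hept-1-en-3-yl]oxan-4-ol | Oc1ccc(/C=C/[C@H]([C@@H]2[C@@H](c3ccc(O)cc3)O[C@@H](CCc3ccc(O)cc3)C[C@@H]2O)[C@@H](O)CCCc2ccc(O)cc2)cc1 | target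

**Summary**

Total step count: 15. Longest linear sequence: 14 steps (steps 1–4 and 6–15; step 5 is a one-step side branch).

Steps most likely to fail:

Step 11. What may go wrong is loss of facial control in the aldol closure (at C4 or C3), or protonation of the samarium enolate before it cyclises. The fallback sets out from 18 and comes back at 23, and no longer asks the aldol for the C4 configuration. The ring is closed by a zinc Reformatsky reaction (activated Zn, THF) and accepted as a mixture of 20 and the C4-epimeric lactone F1. The mixture is arylated as in step 12, giving the epimeric lactol F2 beside 21, and reduced as in step 13, giving the C4-epimeric oxanol F3 beside 23. Both alcohols are oxidised with Dess–Martin periodinane to the single oxan-4-one F4, in which C3, now α to the ketone, should settle equatorial. LiBH(sBu)3 in THF at −78 °C then attacks from the equatorial side and should return the axial alcohol 23.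

Step 9. What may go wrong is poor facial selectivity of the substrate-controlled copper addition next to the silyloxy group, or bromination of other sites in the one-pot operation. The fallback sets out from 14 and comes back at 17. A rhodium-catalysed conjugate addition of potassium vinyltrifluoroborate ([RhCl(C2H4)2]2, chiral diene ligand, Et3N, dioxane/H2O) lets the ligand, not C4', choose the face and gives the 3-vinyl ester F5. Its enolate (LiN(SiMe3)2, Me3SiCl, THF, −78 °C) is then brominated with NBS in a separate operation to give 17.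

Step 14. What may go wrong is slow metathesis at the doubly branched allylic position together with self-metathesis of the styrene partner. The fallback sets out from 23 and comes back at 25: a Heck arylation with aryl iodide 1 (Pd(OAc)2, P(o-tol)3, Et3N, MeCN, 80 °C), in which aryl–Pd adds to the terminal carbon and β-hydride elimination on the benzylic side gives the same (E)-styrene. It makes no new compound.

**Further compounds**

F1 | step 11 | (3S,4R,6S)-4-hydroxy-6-{2-[4-(TBSO)phenyl]ethyl}-3-{(3R,4S)-4-(TBSO)-7-[4-(TBSO)phenyl]hept-1-en-3-yl}oxan-2-one | C=C[C@H]([C@@H]1C(=O)O[C@@H](CCc2ccc(O[Si](C)(C)C(C)(C)C)cc2)C[C@H]1O)[C@@H](O[Si](C)(C)C(C)(C)C)CCCc1ccc(O[Si](C)(C)C(C)(C)C)cc1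
F2 | step 11 | (3S,4R,6S)-2-[4-(TBSO)phenyl]-6-{2-[4-(TBSO)phenyl]ethyl}-3-{(3R,4S)-4-(TBSO)-7-[4-(TBSO)phenyl]hept-1-en-3-yl}oxane-2,4-diol (C2 anomers) | C=C[C@H]([C@@H]1C(O)(c2ccc(O[Si](C)(C)C(C)(C)C)cc2)O[C@@H](CCc2ccc(O[Si](C)(C)C(C)(C)C)cc2)C[C@H]1O)[C@@H](O[Si](C)(C)C(C)(C)C)CCCc1ccc(O[Si](C)(C)C(C)(C)C)cc1
F3 | step 11 | (2S,3S,4R,6S)-2-[4-(TBSO)phenyl]-6-{2-[4-(TBSO)phenyl]ethyl}-3-{(3R,4S)-4-(TBSO)-7-[4-(TBSO)phenyl]hept-1-en-3-yl}oxan-4-ol | C=C[C@H]([C@@H]1[C@@H](c2ccc(O[Si](C)(C)C(C)(C)C)cc2)O[C@@H](CCc2ccc(O[Si](C)(C)C(C)(C)C)cc2)C[C@H]1O)[C@@H](O[Si](C)(C)C(C)(C)C)CCCc1ccc(O[Si](C)(C)C(C)(C)C)cc1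
F4 | step 11 | (2S,3R,6S)-2-[4-(TBSO)phenyl]-6-{2-[4-(TBSO)phenyl]ethyl}-3-{(3R,4S)-4-(TBSO)-7-[4-(TBSO)phenyl]hept-1-en-3-yl}oxan-4-one | C=C[C@H]([C@@H]1[C@@H](c2ccc(O[Si](C)(C)C(C)(C)C)cc2)O[C@@H](CCc2ccc(O[Si](C)(C)C(C)(C)C)cc2)CC1=O)[C@@H](O[Si](C)(C)C(C)(C)C)CCCc1ccc(O[Si](C)(C)C(C)(C)C)cc1
F5 | step 9 | (3S)-1,1-dimethoxy-5-[4-(TBSO)phenyl]pentan-3-yl (3S,4S)-3-ethenyl-4-(TBSO)-7-[4-(TBSO)phenyl]heptanoate | COC(OC)C[C@H](CCc1ccc(O[Si](C)(C)C(C)(C)C)cc1)OC(=O)C[C@@H](C=C)[C@@H](O[Si](C)(C)C(C)(C)C)CCCc1ccc(O[Si](C)(C)C(C)(C)C)cc1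
F0 | step 14 | none | none
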